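Compound numbers 1 to 16 are those of the steps and of the compound list below.

## Analysis of the target

Target 16 consists of three rings joined by two CH2 groups. Ring A is a γ-butyrolactone (O1, C2, C3, C4, C5). Ring B is a 2-pyranone with a free carboxylic acid on its C6, tied through its C4 and a CH2 group to C3 of ring A. Ring C is a 3,4-dimethoxybenzene tied through a benzylic CH2 group to C4 of ring A. The only stereocentres are the neighbouring C3 and C4 of ring A, both R, with the two CH2 arms trans; C3 is alpha to the lactone carbonyl and can be epimerised, C4 cannot. Ring B is the delicate part: it is electrophilic at C2, C4 and C6, it is opened by hydroxide, alkoxides and amines, and the CH2 group on its C4 is a vinylogous alpha position. The free acid, the lactone and the aryl methyl ethers restrict the end game to mild acid. The difficulty is to attach a base-labile pyranone through an sp3 carbon to an enolisable lactone carbon while controlling C4, which has no neighbouring functional group to direct a reagent. The plan rests on the fact that the benzylic carbon on C4 is gamma to the lactone carbonyl C2. C3, C4 and that carbon can therefore be tied as a cyclopropane fused to ring A. With an additional ester on C3 this cyclopropane is doubly activated, and its opening by the aryl nucleophile leaves a stabilised enolate at C3, where the pyranonylmethyl group must go.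

## Retrosynthetic reasoning

**16 back to 15.** The C6 carboxylic acid of ring B is carried as its ethyl ester. Unmasking it last means every carbon–carbon bond is formed on neutral compounds and the C3 equilibration is run without a free acid. The forward step must cleave one ester next to a lactone and a pyranone. Acid is used because base would open ring B, whereas a γ-lactone recloses under acid.

**15 back to 12 (through 14 and 13).** The hydrogen on C3 is replaced by a tert-butoxycarbonyl group. This costs a carbon that is later lost, but it turns C3 into a malonate-type carbon, which makes both bond formations of the key step possible. Going forward, acidolysis gives acid 13, decarboxylation gives the C3 epimers 14, and base equilibration gives the trans ester 15. C3 is thus set under thermodynamic control by C4, so only C4 needs absolute control.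

**12 back to 3, 5 and 10 (key disconnection).** Two bonds are cut: C3 to the CH2 of ring B, and the aryl carbon to the benzylic CH2.
- Cutting the aryl–CH2 bond, rather than the CH2–C4 bond, means C4 is never a reacting centre. The electrophile is cyclopropane lactone 3, the nucleophile is Grignard reagent 5 under copper catalysis, and the resulting enolate 11 captures bromide 10 in the same flask.
- Alkylating a plain lactone enolate with 10 would expose ring B to a hard, strongly basic enolate. Enolate 11 is stabilised by two carbonyl groups and is soft.
- The temporary ester is tert-butyl. An allyl ester, removable with zerovalent palladium under neutral conditions, was weighed first. An allyl ester of so acidic an acid is, however, itself an electrophile for copper-catalysed allylic substitution by 5 while it is still in 3. The tert-butyl ester is inert to the cuprate, shields its own carbonyl, and falls to anhydrous acid that rings A and B tolerate.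
- The forward reaction must attack the cyclopropane CH2 and not a carbonyl group, and 5 must be used up before 10 enters.

**3 back to 1 and 2.** The cyclopropane and ring A are cut together. Malonate 2 supplies C2, C3 and the temporary ester; epoxide 1 supplies C4, C5, the future benzylic carbon and the absolute configuration. This is the known one-step cyclopropanation–lactonisation of malonates with epichlorohydrin.

**5 back to 4.** 5 is the Grignard reagent of aryl bromide 4.

**10 back to 6 and 7 (through 9 and 8).** The C–Br bond goes back to the methyl group of pyranone 9 by radical bromination. Ring B is cut at O1–C2 and at C5–C6, which leads through dienolate 8 to senecioate 6 and oxalate 7. The C6 carboxyl group is thereby present at the correct oxidation level from the start.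

## Alternatives that were turned down

**Alternative 1:** Ring B is cut at its O1–C6 bond and made last.
- Disconnection: the precursor is the (2Z)-enynoic acid A2, in which finished ring A carries at C3 a CH2 group bound to C3 of a hex-2-en-4-ynoic acid with a silyloxymethyl group on the alkyne terminus.
- Forward key step: ZnBr2, or AuCl(PPh3) with AgOTf as a source of monovalent gold, would activate the triple bond. The carboxyl oxygen would add to the far alkyne carbon in a 6-endo-dig closure to give the 6-(silyloxymethyl)pyranone A1. Desilylation and oxidation of the primary alcohol to the acid would follow.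
- For it: ring B does not exist while enolates are in play. C3 could be set kinetically and trans by alkylating a plain lactone enolate with a robust propargylic halide, and the closure runs under nearly neutral conditions. On these points it is stronger than the chosen route, which must take an intact pyranone through an enolate alkylation and a base-mediated equilibration.
- Against it: the 6-endo closure competes with 5-exo closure to an alkylidene butenolide, and the inductively withdrawing CH2O group sits on the alkyne carbon that must accept the oxygen. A2 needs a trisubstituted alkene of defined Z geometry. The C6 carboxyl arrives two oxidation levels too low and must be raised at the end next to benzylic positions and an electron-rich arene. The step count is clearly higher.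
- Comparison: the chosen strategy offers a ring B made in two steps with its carboxyl group already in place, and a convergent union of three fragments in one flask.

**Alternative 2:** Ring A is cut at O1–C2 and C2–C3, with its carbonyl carbon taken from carbon monoxide.
- Disconnection: the precursor is the homopropargylic alcohol A4, with C4 as a lone stereocentre in an open chain and ring B (as its tert-butyl ester) on the alkyne terminus.
- Forward key step: under CO with PdCl2(PPh3)2 and SnCl2 the primary alcohol would give an alkoxycarbonyl complex of divalent palladium. This adds syn across the triple bond in a 5-exo-dig closure, and protonolysis leaves the (E)-alkylidene lactone A3.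
- For it: ring closure, the C2–C3 bond and the carbonyl group come in one catalytic step. Ring B is attached by cross-coupling and never acts as an alkylating agent. In atom economy at ring A it is stronger than the chosen route.
- Against it: A3 still needs hydrogen added across the exocyclic double bond, which is conjugated with both double bonds of ring B, so neither hydrogenation nor hydride conjugate reduction can be expected to single it out. Hydrogen delivered anti to the C4 arm gives the cis lactone, so the equilibration of the chosen route is not avoided. The stereocentre of A4 needs an auxiliary or an enzyme over several steps.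
- Comparison: the chosen route takes C4 from the chiral pool in one step and needs no reduction near ring B.

**Alternative 3:** The C4–C5 bond of ring A is cut, and C5 is delivered from a silicon tether on a benzylic alcohol that is deleted afterwards.
- Disconnection: the precursor is the (bromomethyl)dimethylsilyl ether A6, an alpha-(pyranonylmethyl) enoate whose gamma carbon carries the aryl group and the tether.
- Forward key step: Bu3SnH with AIBN would generate the alpha-silyl radical, which adds 5-exo-trig to the beta carbon of the enoate and closes an oxasilolane. The ester-stabilised radical at the future C3 then takes hydrogen from the stannane to give A5. Tamao–Fleming oxidation, lactonisation and benzylic deoxygenation would complete ring A.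
- For it: the tethered closure is dependable and places the new chain trans to the aryl group across the five-membered ring. The conditions are neutral, so ring B meets no enolate. In that respect it is as strong as the chosen route or stronger.
- Against it: three stereocentres are made and one is discarded, and that one, the only source of absolute configuration, must itself be made enantioselectively. C3 is set by hydrogen transfer to an open-chain radical with little bias. Ring B is a good acceptor for stannyl and carbon radicals. Oxidative C–Si cleavage needs fluoride and basic peroxide, which attack a pyranone, and benzylic hydrogenolysis competes with saturation of ring B. Tin is used stoichiometrically.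
- Comparison: the chosen strategy needs no sacrificial stereocentre, takes C4 unchanged from a commercial epoxide, and needs roughly half the steps.

Key step: step 5

Remark: 14 is the pair of C3 epimers (its SMILES leaves C3 open), and 8 is drawn as the (2Z,4Z) isomer that can cyclise; its double-bond isomers interconvert through keto tautomers under the acid of step 3.

## Route

Step 1
Reactants: 1 (R)-epichlorohydrin [(2R)-2-(chloromethyl)oxirane]; 2 di-tert-butyl malonate
Product: 3 tert-butyl (1R,5R)-2-oxo-3-oxabicyclo[3.1.0]hexane-1-carboxylate
Conditions: t-BuOK (1.05 equiv), t-BuOH, 25 to 60 °C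
Reagents that add atoms: none
Why: Known malonate–epichlorohydrin cyclopropanation–lactonisation: the malonate anion opens the epoxide at its CH2 end, the alkoxide closes a new epoxide by displacing chloride, the malonate anion opens that epoxide in a 3-exo-tet closure with inversion, and the cis CH2O group lactonises onto the adjacent ester. C5 of 3 (later C4 of ring A) comes from 1 and the ring fusion can only be cis, which fixes C1. A minor path by direct chloride displacement would give the enantiomer, so the enantiomeric purity of 3 should be checked.

Step 2
Reactants: 4 4-bromo-1,2-dimethoxybenzene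
Product: 5 (3,4-dimethoxyphenyl)magnesium bromide (THF solution, titrated)
Conditions: Mg turnings, I2 (cat.), THF, 40–60 °C
Reagents that add atoms: magnesium, [Mg]
Why: Grignard formation by direct insertion of magnesium into an aryl bromide; the methyl ethers are inert, and titration gives the exact amount needed in step 5.

Step 3
Reactants: 6 ethyl 3-methylbut-2-enoate; 7 diethyl oxalate
Product: 9 ethyl 4-methyl-2-oxo-2H-pyran-6-carboxylate, via potassium dienolate 8 (not isolated)
Conditions: KOEt (1.05 equiv), Et2O–EtOH, 0 °C to rt; solvent removed; then anhydrous HCl in EtOH (3 M), 70 °C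
Reagents that add atoms: none
Why: Vinylogous Claisen condensation: the extended enolate of 6 is acylated at its gamma carbon by 7 and the product is held as the conjugated enolate 8. On acidification the enol oxygen attacks the unsaturated ester and expels ethanol (acid-catalysed enol lactonisation to a 2-pyranone). Ethanolic acid keeps the C6 ester as the ethyl ester.

Step 4
Reactants: 9 ethyl 4-methyl-2-oxo-2H-pyran-6-carboxylate
Product: 10 ethyl 4-(bromomethyl)-2-oxo-2H-pyran-6-carboxylate
Conditions: NBS (1.05 equiv), AIBN (5 mol%), PhCF3, 85 °C
Reagents that add atoms: N-bromosuccinimide, O=C1CCC(=O)N1Br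
Why: Wohl–Ziegler bromination: hydrogen abstraction from the 4-methyl group gives an allyl-type radical delocalised onto C3 and the C2 carbonyl of the pyranone, which takes bromine at the exocyclic carbon. The ester on C6 makes the ring electron-poor and disfavours ionic bromination at C3 or C5; stopping short of full conversion limits the dibromide.

Step 5
Reactants: 3 tert-butyl (1R,5R)-2-oxo-3-oxabicyclo[3.1.0]hexane-1-carboxylate; 5 (3,4-dimethoxyphenyl)magnesium bromide; 10 ethyl 4-(bromomethyl)-2-oxo-2H-pyran-6-carboxylate
Product: 12 tert-butyl (3S,4R)-4-(3,4-dimethoxybenzyl)-3-{[6-(ethoxycarbonyl)-2-oxo-2H-pyran-4-yl]methyl}-2-oxotetrahydrofuran-3-carboxylate, via bromomagnesium enolate 11 (not isolated)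
Conditions: 3, CuI (10 mol%), THF, −40 °C; 5 (1.0 equiv, slow addition), −40 to −20 °C; then DMPU, 10 (1.1 equiv), −20 °C to rt
Reagents that add atoms: none
Why: CuI and 5 give an aryl cuprate of monovalent copper, which attacks the unsubstituted cyclopropane carbon C6 of 3 in an SN2-like oxidative addition with the bond to C1 as leaving group; reductive elimination from the aryl(alkyl) intermediate of trivalent copper forms the aryl–CH2 bond and returns monovalent copper. The closest known reaction type is the copper-catalysed homoconjugate addition of Grignard reagents to doubly activated cyclopropanes, established on this bicyclic lactone class with alkyl reagents, followed by the classical C-alkylation of a 2-alkoxycarbonyl lactone enolate with an activated primary bromide. No ring is closed: the three-membered ring opens, driven by its strain and by the two acceptor groups on C1. C5 of 3, which becomes C4 of ring A, is not a reacting centre and keeps the configuration taken from 1. Enolate 11, chelated by magnesium and loosened by DMPU, displaces bromide from 10 at the primary carbon; the new quaternary centre C3 is controlled by the neighbouring C4 substituent, the electrophile entering on the face opposite the dimethoxybenzyl arm, and since this centre is erased in step 6 incomplete selectivity costs nothing. The step needs attack at the cyclopropane CH2 rather than at the ring CH or a carbonyl (secured by copper catalysis at low temperature, steric access and the bulky tert-butyl ester), no aryl metal left when 10 enters (secured by one equivalent of titrated 5 and complete opening first), and C-alkylation at CH2Br rather than attack on ring B (secured by the soft, weakly basic enolate and the high SN2 reactivity of the allylic-type bromide).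

Step 6
Reactants: 12 tert-butyl (3S,4R)-4-(3,4-dimethoxybenzyl)-3-{[6-(ethoxycarbonyl)-2-oxo-2H-pyran-4-yl]methyl}-2-oxotetrahydrofuran-3-carboxylate
Product: 14 ethyl 4-{[(4R)-4-(3,4-dimethoxybenzyl)-2-oxotetrahydrofuran-3-yl]methyl}-2-oxo-2H-pyran-6-carboxylate as the mixture of C3 epimers, via carboxylic acid 13 (not isolated)
Conditions: TFA–CH2Cl2 (1:3), 0 °C to rt; evaporate; toluene or xylene, 110–135 °C
Reagents that add atoms: none
Why: Acidolysis of the tert-butyl ester (E1 loss of isobutene) gives the malonic-type acid 13, which decarboxylates on heating through the cyclic six-membered transition state; the enol so formed is protonated on either face, so C3 is obtained as a mixture. Ring B, its ethyl ester, ring A and the aryl ethers are stable to anhydrous TFA, and C4 is not involved. Et3SiH can be added as a cation scavenger should the electron-rich ring C be tert-butylated.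

Step 7
Reactants: 14 ethyl 4-{[(4R)-4-(3,4-dimethoxybenzyl)-2-oxotetrahydrofuran-3-yl]methyl}-2-oxo-2H-pyran-6-carboxylate (C3 epimers)
Product: 15 ethyl 4-{[(3R,4R)-4-(3,4-dimethoxybenzyl)-2-oxotetrahydrofuran-3-yl]methyl}-2-oxo-2H-pyran-6-carboxylate
Conditions: DBU (0.3 equiv), toluene, 60 °C, N2
Reagents that add atoms: none
Why: Thermodynamic epimerisation: reversible deprotonation at C3 by the non-nucleophilic amidine moves the mixture towards the trans lactone, in which the two CH2 arms on adjacent ring carbons avoid each other, as is general for 3,4-dibenzylbutyrolactones; C4 has no acidic hydrogen and is unchanged. The CH2 group on ring B may also be deprotonated, but it is not stereogenic and reprotonation restores the pyranone; residual cis isomer is separated and resubmitted.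

Step 8
Reactants: 15 ethyl 4-{[(3R,4R)-4-(3,4-dimethoxybenzyl)-2-oxotetrahydrofuran-3-yl]methyl}-2-oxo-2H-pyran-6-carboxylate
Product: 16 4-{[(3R,4R)-4-(3,4-dimethoxybenzyl)-2-oxotetrahydrofuran-3-yl]methyl}-2-oxo-2H-pyran-6-carboxylic acid
Conditions: 6 M aq. HCl–1,4-dioxane (1:1), 80 °C
Reagents that add atoms: water, O
Why: Acid-catalysed ester hydrolysis (AAC2) avoids hydroxide, which would open ring B; 2-pyranone-6-carboxylic acids are stable in hot mineral acid. Ring A recloses under acid, aryl methyl ethers withstand aqueous HCl at this temperature, and C3 already has its thermodynamically preferred configuration.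

## Compound list

1 | (R)-epichlorohydrin, (2R)-2-(chloromethyl)oxirane | ClC[C@H]1CO1 | starting material
2 | di-tert-butyl malonate | CC(C)(C)OC(=O)CC(=O)OC(C)(C)C | starting material
3 | tert-butyl (1R,5R)-2-oxo-3-oxabicyclo[3.1.0]hexane-1-carboxylate (cis-fused; C5 becomes C4 of the target; the tert-butyl ester outranks the lactone carbonyl at C1) | C1[C@H]2COC(=O)[C@@]12C(=O)OC(C)(C)C | intermediate
4 | 4-bromo-1,2-dimethoxybenzene | COc1ccc(Br)cc1OC | starting material
5 | (3,4-dimethoxyphenyl)magnesium bromide | COc1ccc([Mg]Br)cc1OC | intermediate
6 | ethyl 3-methylbut-2-enoate | CCOC(=O)C=C(C)C | starting material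
7 | diethyl oxalate | CCOC(=O)C(=O)OCC | starting material
8 | potassium (2Z,4Z)-1,6-diethoxy-4-methyl-1,6-dioxohexa-2,4-dien-2-olate | CCOC(=O)/C=C(C)\C=C(/[O-])C(=O)OCC.[K+] | intermediate
9 | ethyl 4-methyl-2-oxo-2H-pyran-6-carboxylate | CCOC(=O)c1cc(C)cc(=O)o1 | intermediate
10 | ethyl 4-(bromomethyl)-2-oxo-2H-pyran-6-carboxylate | CCOC(=O)c1cc(CBr)cc(=O)o1 | intermediate
11 | bromomagnesium enolate of tert-butyl (4R)-4-(3,4-dimethoxybenzyl)-2-oxotetrahydrofuran-3-carboxylate | COc1ccc(C[C@H]2COC([O-])=C2C(=O)OC(C)(C)C)cc1OC.[Mg+2].[Br-] | intermediate
12 | tert-butyl (3S,4R)-4-(3,4-dimethoxybenzyl)-3-{[6-(ethoxycarbonyl)-2-oxo-2H-pyran-4-yl]methyl}-2-oxotetrahydrofuran-3-carboxylate (pyranonylmethyl group trans to the dimethoxybenzyl group) | COc1ccc(C[C@H]2COC(=O)[C@]2(C(=O)OC(C)(C)C)Cc2cc(C(=O)OCC)oc(=O)c2)cc1OC | intermediate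
13 | (3R,4R)-4-(3,4-dimethoxybenzyl)-3-{[6-(ethoxycarbonyl)-2-oxo-2H-pyran-4-yl]methyl}-2-oxotetrahydrofuran-3-carboxylic acid | COc1ccc(C[C@H]2COC(=O)[C@]2(C(=O)O)Cc2cc(C(=O)OCC)oc(=O)c2)cc1OC | intermediate
14 | ethyl 4-{[(4R)-4-(3,4-dimethoxybenzyl)-2-oxotetrahydrofuran-3-yl]methyl}-2-oxo-2H-pyran-6-carboxylate, mixture of C3 epimers | COc1ccc(C[C@H]2COC(=O)C2Cc2cc(C(=O)OCC)oc(=O)c2)cc1OC | intermediate
15 | ethyl 4-{[(3R,4R)-4-(3,4-dimethoxybenzyl)-2-oxotetrahydrofuran-3-yl]methyl}-2-oxo-2H-pyran-6-carboxylate (trans) | COc1ccc(C[C@H]2COC(=O)[C@@H]2Cc2cc(C(=O)OCC)oc(=O)c2)cc1OC | intermediate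
16 | 4-{[(3R,4R)-4-(3,4-dimethoxybenzyl)-2-oxotetrahydrofuran-3-yl]methyl}-2-oxo-2H-pyran-6-carboxylic acid (trans) | COc1ccc(C[C@H]2COC(=O)[C@@H]2Cc2cc(C(=O)O)oc(=O)c2)cc1OC | target

## Step count and least certain steps

Total step count: 8. Longest linear sequence: 6 steps (steps 3, 4, 5, 6, 7, 8).

**Step 5 (key step).** The most likely failure is slow C-alkylation of the magnesium-chelated enolate 11. On warming, 10 would then be consumed by proton transfer from its CH2Br group or by conjugate attack on ring B. Arylation of ring B by leftover aryl metal, and direct carbonyl addition of 5 to 3 if copper turnover is slow, are further risks. Fallback: the two events are separated. From 3 and 5 the copper-catalysed opening is run as before and quenched with aqueous NH4Cl to give tert-butyl (4R)-4-(3,4-dimethoxybenzyl)-2-oxotetrahydrofuran-3-carboxylate F1. F1 is then alkylated with 10 using K2CO3 in acetone at room temperature, a classical alkylation of a beta-dicarbonyl compound through its potassium enolate under conditions that bromomethyl-2-pyranones tolerate. This returns to the route at 12.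

**Step 7.** The most likely failure is base-induced degradation of ring B before the C3 epimers reach equilibrium (deprotonation of the CH2 group on its C4 followed by self-condensation, or ring opening by traces of nucleophile). An equilibrium that leaves an inconvenient share of the cis lactone is the other risk. Fallback: C3 is set by kinetic alkylation instead of equilibration.
- From 3 and 5, tert-butyl (4R)-4-(3,4-dimethoxybenzyl)-2-oxotetrahydrofuran-3-carboxylate F1 is prepared as in the fallback to step 5.
- TFA in CH2Cl2 converts F1 into (4R)-4-(3,4-dimethoxybenzyl)-2-oxotetrahydrofuran-3-carboxylic acid F2, which decarboxylates in hot toluene to (4R)-4-(3,4-dimethoxybenzyl)dihydrofuran-2(3H)-one F3.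
- LiN(SiMe3)2 in THF at −78 °C gives the lithium enolate of that lactone, F4. Adding it to 10 at −78 °C should give the trans lactone directly, the electrophile entering anti to the C4 arm, a well-precedented trans-selective alkylation of 4-benzylbutyrolactone enolates.
- This returns to the route at 15 and bypasses 12 to 14. It puts a hard enolate next to ring B, which is why it is the fallback and not the plan.

**Step 4.** The most likely failure is over-bromination to the dibromomethyl compound and ionic bromination of the ring at C3 or C5, with a difficult separation from unreacted 9. Fallback: the oxidation level is adjusted through oxygen. From 9, SeO2 in hot 1,4-dioxane (Riley oxidation of the vinylogous methyl group) gives ethyl 4-formyl-2-oxo-2H-pyran-6-carboxylate F5. NaBH4 in EtOH–THF at −20 °C reduces only the aldehyde to ethyl 4-(hydroxymethyl)-2-oxo-2H-pyran-6-carboxylate F6. CBr4 and PPh3 in CH2Cl2 at 0 °C (Appel reaction) then give 10.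

**Step 3.** The most likely failure is incomplete enol lactonisation in ethanolic acid, or competing self-condensation of the keto diester, giving 9 in poor purity. Fallback: the known hydrolytic closure is used. From 6 and 7 the condensation is run as before and crude 8 is heated in concentrated aqueous HCl, which cyclises and hydrolyses it to 4-methyl-2-oxo-2H-pyran-6-carboxylic acid F7, collected by filtration. Fischer esterification with EtOH and catalytic H2SO4 returns to the route at 9.

**Step 8.** The most likely failure is hydrolysis too slow under conditions mild enough to spare the aryl methyl ethers; forcing would bring ether cleavage and drift of C3 towards the equilibrium mixture. Fallback: the C6 carboxyl is carried as a tert-butyl ester, so that no hydrolysis is needed.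
- From 9, hot 6 M aqueous HCl gives 4-methyl-2-oxo-2H-pyran-6-carboxylic acid F7; the simple pyranone has nothing else to lose.
- tert-Butyl 2,2,2-trichloroacetimidate with catalytic BF3·OEt2 gives tert-butyl 4-methyl-2-oxo-2H-pyran-6-carboxylate F8.
- NBS and AIBN as in step 4 give tert-butyl 4-(bromomethyl)-2-oxo-2H-pyran-6-carboxylate F9.
- The conditions of step 5 with 3 and 5 (through enolate 11) give tert-butyl (3S,4R)-3-{[6-(tert-butoxycarbonyl)-2-oxo-2H-pyran-4-yl]methyl}-4-(3,4-dimethoxybenzyl)-2-oxotetrahydrofuran-3-carboxylate F10.
- TFA removes both tert-butyl groups to give (3R,4R)-3-[(6-carboxy-2-oxo-2H-pyran-4-yl)methyl]-4-(3,4-dimethoxybenzyl)-2-oxotetrahydrofuran-3-carboxylic acid F11. In hot toluene F11 loses the C3 carboxyl to give 4-{[(4R)-4-(3,4-dimethoxybenzyl)-2-oxotetrahydrofuran-3-yl]methyl}-2-oxo-2H-pyran-6-carboxylic acid as its C3 epimers F12.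
- DBU (2.5 equiv) in toluene–THF equilibrates the carboxylate salt to the trans isomer, and acidification returns to the route at 16.

## Further compounds

F1 | step 5 | tert-butyl (4R)-4-(3,4-dimethoxybenzyl)-2-oxotetrahydrofuran-3-carboxylate (C3 epimers, interconverting through the enol) | COc1ccc(C[C@H]2COC(=O)C2C(=O)OC(C)(C)C)cc1OC
F2 | step 7 | (4R)-4-(3,4-dimethoxybenzyl)-2-oxotetrahydrofuran-3-carboxylic acid (C3 epimers) | COc1ccc(C[C@H]2COC(=O)C2C(=O)O)cc1OC
F3 | step 7 | (4R)-4-(3,4-dimethoxybenzyl)dihydrofuran-2(3H)-one | COc1ccc(C[C@H]2COC(=O)C2)cc1OC
F4 | step 7 | lithium enolate of (4R)-4-(3,4-dimethoxybenzyl)dihydrofuran-2(3H)-one | COc1ccc(C[C@H]2COC([O-])=C2)cc1OC.[Li+]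
F5 | step 4 | ethyl 4-formyl-2-oxo-2H-pyran-6-carboxylate | CCOC(=O)c1cc(C=O)cc(=O)o1
F6 | step 4 | ethyl 4-(hydroxymethyl)-2-oxo-2H-pyran-6-carboxylate | CCOC(=O)c1cc(CO)cc(=O)o1
F7 | step 3 | 4-methyl-2-oxo-2H-pyran-6-carboxylic acid | Cc1cc(C(=O)O)oc(=O)c1
F8 | step 8 | tert-butyl 4-methyl-2-oxo-2H-pyran-6-carboxylate | Cc1cc(C(=O)OC(C)(C)C)oc(=O)c1
F9 | step 8 | tert-butyl 4-(bromomethyl)-2-oxo-2H-pyran-6-carboxylate | BrCc1cc(C(=O)OC(C)(C)C)oc(=O)c1
F10 | step 8 | tert-butyl (3S,4R)-3-{[6-(tert-butoxycarbonyl)-2-oxo-2H-pyran-4-yl]methyl}-4-(3,4-dimethoxybenzyl)-2-oxotetrahydrofuran-3-carboxylate | COc1ccc(C[C@H]2COC(=O)[C@]2(C(=O)OC(C)(C)C)Cc2cc(C(=O)OC(C)(C)C)oc(=O)c2)cc1OC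
F11 | step 8 | (3R,4R)-3-[(6-carboxy-2-oxo-2H-pyran-4-yl)methyl]-4-(3,4-dimethoxybenzyl)-2-oxotetrahydrofuran-3-carboxylic acid | COc1ccc(C[C@H]2COC(=O)[C@]2(C(=O)O)Cc2cc(C(=O)O)oc(=O)c2)cc1OC
F12 | step 8 | 4-{[(4R)-4-(3,4-dimethoxybenzyl)-2-oxotetrahydrofuran-3-yl]methyl}-2-oxo-2H-pyran-6-carboxylic acid, mixture of C3 epimers | COc1ccc(C[C@H]2COC(=O)C2Cc2cc(C(=O)O)oc(=O)c2)cc1OC
A1 | alternative 1 | (3R,4R)-3-{[6-({[tert-butyl(dimethyl)silyl]oxy}methyl)-2-oxo-2H-pyran-4-yl]methyl}-4-(3,4-dimethoxybenzyl)dihydrofuran-2(3H)-one | COc1ccc(C[C@H]2COC(=O)[C@@H]2Cc2cc(CO[Si](C)(C)C(C)(C)C)oc(=O)c2)cc1OC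
A2 | alternative 1 | (2Z)-6-{[tert-butyl(dimethyl)silyl]oxy}-3-{[(3R,4R)-4-(3,4-dimethoxybenzyl)-2-oxotetrahydrofuran-3-yl]methyl}hex-2-en-4-ynoic acid | COc1ccc(C[C@H]2COC(=O)[C@@H]2C/C(=C/C(=O)O)C#CCO[Si](C)(C)C(C)(C)C)cc1OC
A3 | alternative 2 | tert-butyl 4-{(E)-[(4R)-4-(3,4-dimethoxybenzyl)-2-oxodihydrofuran-3(2H)-ylidene]methyl}-2-oxo-2H-pyran-6-carboxylate | COc1ccc(C[C@H]2COC(=O)/C2=C/c2cc(C(=O)OC(C)(C)C)oc(=O)c2)cc1OC
A4 | alternative 2 | tert-butyl 4-[(3R)-3-(3,4-dimethoxybenzyl)-4-hydroxybut-1-yn-1-yl]-2-oxo-2H-pyran-6-carboxylate | COc1ccc(C[C@@H](CO)C#Cc2cc(C(=O)OC(C)(C)C)oc(=O)c2)cc1OC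
A5 | alternative 3 | methyl (2R)-2-[(4S,5R)-5-(3,4-dimethoxyphenyl)-2,2-dimethyl-1,2-oxasilolan-4-yl]-3-[6-(ethoxycarbonyl)-2-oxo-2H-pyran-4-yl]propanoate | COc1ccc([C@@H]2O[Si](C)(C)C[C@H]2[C@H](C(=O)OC)Cc2cc(C(=O)OCC)oc(=O)c2)cc1OC
A6 | alternative 3 | methyl (2E,4R)-4-{[(bromomethyl)(dimethyl)silyl]oxy}-4-(3,4-dimethoxyphenyl)-2-{[6-(ethoxycarbonyl)-2-oxo-2H-pyran-4-yl]methyl}but-2-enoate | COc1ccc([C@H](O[Si](C)(C)CBr)/C=C(\Cc2cc(C(=O)OCC)oc(=O)c2)C(=O)OC)cc1OC
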